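I decided to reckon this flask from two rates, the two at which substrate leaves it at the start.

| flask | substrate | remark | time |
|---|---|---|---|
| east | 0.065 M | run made earlier |  |
| north-west | 0.098 M | run made earlier |  |
| flask | 0.13 M |  | 2.5 min |

| run | time / s | product / % | substrate / % |
|---|---|---|---|
| east | 25.0 | 3 | 59 |
| east | 50.0 | 9 | 41 |
| east | 60.0 | 12 | 38 |
| east | 90.0 | 13 | 27 |
| north-west | 10.0 | 1 | 75 |
| north-west | 15.0 | 0 | 67 |
| north-west | 40.0 | 8 | 43 |
| north-west | 90.0 | 11 | 24 |

(each reading ± 1.5 percentage points)

- amount of product in percent of the substrate charged, at 15 s, 50 s and 2.5 min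

Substrate has two exits, and product lies behind the first. Each unit leaves towards intermediate at a fractional rate a and towards homo dimer at b·c(substrate). Fractional loss should therefore climb in a straight line with concentration. The first reading of each earlier run gives one rough point, with the charge standing in for c(substrate):

east: ln(charged/left)/time = 0.0211 s⁻¹
north-west: ln(charged/left)/time = 0.0288 s⁻¹
slope: b = 0.232 M⁻¹ s⁻¹
intercept: a = 0.00601 s⁻¹
a/b = 0.0259 M

This last value is the crossover concentration, where the two exits run equally fast. It is a reading, and a rough one: the scatter moves the north-west point by 0.00200 s⁻¹.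

In the flask, b·c(substrate) starts at 0.0302 s⁻¹, faster than a by a factor of 5.02. I therefore expected 16.6% of the first substrate lost to head towards product. The first exit should lead once substrate falls below 19.9% of the charge.

The forecast gave 1%, 6% and 16%, reasoning that “Higher charge diverts more to dimer”.

The flask gave 1.74%, 7.34% and 11.9%, so the forecast held.

    2 substrate → homo dimer (k = 0.140 M⁻¹ s⁻¹)
    substrate ⇌ intermediate (K = 0.390, k = 0.00690 s⁻¹)
    intermediate ⇌ product (K = 2.50, k = 0.0380 s⁻¹)

At the start, the flask's substrate went to homo dimer 5.3 times as fast as forward into intermediate, and by 0.250 min dimerisation had 47% of its turnover up to 2.5 min behind it. In the flask, c(substrate) was 0.0290 M at 1.25 min, above the crossover, and 0.0169 M at 2.50 min, below it. In the east run, the same 0.0259 M is 39.8% of the charge, and substrate read 41% at 50.0 s.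

The earlier runs and the new flask were computed on assumed constants; noise was put on by code.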